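**Retrosynthetic overview**
- The target is 6-hydroxy-7-methoxy-3-(3,4,5-trimethoxyphenyl)chromen-4-one. The C6 phenol is carried as a benzyl ether and freed last by hydrogenolysis.
- The C2=C3 double bond of ring C is traced back to a tertiary alcohol at C3, that is, to dehydration of a 3-hydroxy-3-arylchroman-4-one.
- Key disconnection: the C3–C4 bond of ring C, which joins the C4 carbonyl carbon on ring A to the aryl-bearing C3. Cutting it leaves a salicylaldehyde carbon (C4) and a phenacyl ketone carbon (C3), both electrophiles, so C4 must react as an acyl anion in a carbene-catalysed crossed benzoin closure.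
- The keto aldehyde is opened at the O1–C2 ether bond to a salicylaldehyde and an alpha-bromo ketone; the salicylaldehyde comes from ortho-formylation of a phenol.
- Ring order: rings A and B are bought intact; ring C is the only ring formed, in the benzoin step.

Key step: step 3

Assumption: both starting materials are taken as catalogue compounds, and because the target is achiral the ketol of the key step is accepted as a racemate.

**Step 1**
Reactants: 1 4-(benzyloxy)-3-methoxyphenol
Product: 3 5-(benzyloxy)-2-hydroxy-4-methoxybenzaldehyde, via hydroxymethylphenol 2 (not isolated)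
Conditions: MgCl2, Et3N, (CH2O)n, MeCN, reflux; then 1 M HCl
Reagents that add atoms: paraformaldehyde (as formaldehyde), C=O
Why: Magnesium-mediated ortho-formylation of a phenol (Casiraghi–Skattebøl conditions): the magnesium phenoxide of 1 delivers formaldehyde through a chelate to the ortho position, here the open C6 site para to the methoxy group and not the crowded C2 site between the two oxygens, and the hydroxymethyl compound 2 is oxidised in the flask by hydride transfer to a second formaldehyde.

**Step 2**
Reactants: 3 5-(benzyloxy)-2-hydroxy-4-methoxybenzaldehyde; 4 2-bromo-1-(3,4,5-trimethoxyphenyl)ethanone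
Product: 5 5-(benzyloxy)-4-methoxy-2-[2-oxo-2-(3,4,5-trimethoxyphenyl)ethoxy]benzaldehyde
Conditions: K2CO3, acetone, rt
Reagents that add atoms: none
Why: Williamson ether synthesis: the phenoxide of 3 displaces bromide from the very SN2-reactive alpha-bromo ketone 4 at room temperature, where the follow-up aldol closure to a benzofuran (Rap–Stoermer reaction) is slow, the more so as the aldehyde is deactivated by the para methoxy group.

**Step 3**
Reactants: 5 5-(benzyloxy)-4-methoxy-2-[2-oxo-2-(3,4,5-trimethoxyphenyl)ethoxy]benzaldehyde
Product: 7 racemic 6-(benzyloxy)-3-hydroxy-7-methoxy-3-(3,4,5-trimethoxyphenyl)chroman-4-one, via Breslow enaminol 6 (not isolated)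
Conditions: 2-(pentafluorophenyl)-6,7-dihydro-5H-pyrrolo[2,1-c][1,2,4]triazol-2-ium tetrafluoroborate (20 mol%), DBU (15 mol%), THF (0.05 M), rt, Ar
Reagents that add atoms: none
Why: DBU deprotonates the triazolium salt to the free carbene, which adds to the aldehyde carbonyl of 5, and proton transfer gives the nucleophilic Breslow enaminol 6, whose carbinol carbon (the future C4) attacks the carbonyl carbon of the tethered aryl ketone (the future C3) before the carbene is expelled from the resulting alkoxide to release ketol 7. The closest known reaction is the carbene-catalysed intramolecular crossed aldehyde–ketone benzoin reaction of 2-(2-oxo-2-arylethoxy)benzaldehydes to 3-hydroxychroman-4-ones, of which this is a direct case. Ring C closes in a 6-exo-trig mode over the atoms C4, C4a, C8a, O1, C2 and C3. The one new stereocentre, C3, is not controlled because the catalyst is achiral, so 7 should form as a racemate, which is harmless since C3 becomes trigonal in step 4. The step needs chemoselectivity for acyl anion addition over the base-induced aldol closure of the ketone enolate onto the aldehyde, which would end in a 2-aroylbenzofuran, and over intermolecular homo-benzoin coupling. The substrate secures this because only the aldehyde can form a Breslow intermediate, the ketone carbon lies five bonds from the aldehyde carbon so that closure is fast, the para methoxy group makes the aldehyde a poor aldol acceptor, and DBU is kept below the loading of the azolium salt at high dilution so that little free base is present.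

**Step 4**
Reactants: 7 racemic 6-(benzyloxy)-3-hydroxy-7-methoxy-3-(3,4,5-trimethoxyphenyl)chroman-4-one
Product: 9 6-(benzyloxy)-7-methoxy-3-(3,4,5-trimethoxyphenyl)-4H-chromen-4-one, via chlorosulfite ester 8 (not isolated)
Conditions: SOCl2, pyridine, CH2Cl2, 0 °C to rt
Reagents that add atoms: none
Why: Dehydration of a tertiary alcohol through its chlorosulfite: SOCl2 converts the C3 hydroxyl into the chlorosulfite 8, pyridine removes a C2 hydrogen in an anti elimination with loss of SO2 and chloride, and since C3 has beta-hydrogens only at C2 the sole alkene possible is the conjugated C2=C3 bond of the chromone.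

**Step 5**
Reactants: 9 6-(benzyloxy)-7-methoxy-3-(3,4,5-trimethoxyphenyl)-4H-chromen-4-one
Product: 10 6-hydroxy-7-methoxy-3-(3,4,5-trimethoxyphenyl)-4H-chromen-4-one
Conditions: H2 (1 atm), Pd/C, EtOAc–MeOH, rt
Reagents that add atoms: none
Why: Catalytic hydrogenolysis of a benzyl aryl ether: the benzylic C–O bond is cleaved on palladium at one atmosphere of hydrogen much faster than the vinylogous ester C2=C3 bond is saturated, and the four methyl ethers are inert.

**Compound list**
1 | 4-(benzyloxy)-3-methoxyphenol | COc1cc(O)ccc1OCc1ccccc1 | starting material
2 | 4-(benzyloxy)-2-(hydroxymethyl)-5-methoxyphenol (present as its magnesium salt) | COc1cc(O)c(CO)cc1OCc1ccccc1 | intermediate (not isolated)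
3 | 5-(benzyloxy)-2-hydroxy-4-methoxybenzaldehyde | COc1cc(O)c(C=O)cc1OCc1ccccc1 | intermediate
4 | 2-bromo-1-(3,4,5-trimethoxyphenyl)ethanone | O=C(CBr)c1cc(OC)c(OC)c(OC)c1 | starting material
5 | 5-(benzyloxy)-4-methoxy-2-[2-oxo-2-(3,4,5-trimethoxyphenyl)ethoxy]benzaldehyde | COc1cc(OCC(=O)c2cc(OC)c(OC)c(OC)c2)c(C=O)cc1OCc1ccccc1 | intermediate
6 | Breslow enaminol of 5: the aldehyde carbon bears OH and is doubly bonded to C3 of the 2-(pentafluorophenyl)-6,7-dihydro-5H-pyrrolo[2,1-c][1,2,4]triazol-3-ylidene unit; double-bond geometry not defined | COc1cc(OCC(=O)c2cc(OC)c(OC)c(OC)c2)c(cc1OCc1ccccc1)C(O)=C1N(c2c(F)c(F)c(F)c(F)c2F)N=C2CCCN12 | intermediate (not isolated)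
7 | racemic 6-(benzyloxy)-3-hydroxy-7-methoxy-3-(3,4,5-trimethoxyphenyl)chroman-4-one | COc1cc2OCC(O)(c3cc(OC)c(OC)c(OC)c3)C(=O)c2cc1OCc1ccccc1 | intermediate
8 | racemic chlorosulfite ester of 7 at the C3 oxygen | COc1cc2OCC(OS(=O)Cl)(c3cc(OC)c(OC)c(OC)c3)C(=O)c2cc1OCc1ccccc1 | intermediate (not isolated)
9 | 6-(benzyloxy)-7-methoxy-3-(3,4,5-trimethoxyphenyl)-4H-chromen-4-one | COc1cc2occ(-c3cc(OC)c(OC)c(OC)c3)c(=O)c2cc1OCc1ccccc1 | intermediate
10 | 6-hydroxy-7-methoxy-3-(3,4,5-trimethoxyphenyl)-4H-chromen-4-one | COc1cc2occ(-c3cc(OC)c(OC)c(OC)c3)c(=O)c2cc1O | target

**Total step count:** 5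
**Longest linear sequence:** 5 steps (from 1)

**Steps most likely to fail**

Step 3. The carbene may add only sluggishly to the electron-rich aldehyde, so that enolisation of the phenacyl ether and aldol closure onto the aldehyde, or intermolecular benzoin coupling, take over. The fallback sets out from salicylaldehyde 3 and comes back to the route at isoflavone 9; it gives up the C3–C4 closure and builds ring C the classical way through a deoxybenzoin. Addition of 3,4,5-trimethoxybenzylmagnesium chloride (excess, THF, 0 °C; the first equivalent is consumed by the phenol) to 3 should give the racemic carbinol 4-(benzyloxy)-2-[1-hydroxy-2-(3,4,5-trimethoxyphenyl)ethyl]-5-methoxyphenol F1. Oxidation of the benzylic alcohol with activated MnO2 in CH2Cl2 should give the deoxybenzoin 1-[5-(benzyloxy)-2-hydroxy-4-methoxyphenyl]-2-(3,4,5-trimethoxyphenyl)ethanone F2. Heating F2 with N,N-dimethylformamide dimethyl acetal (toluene, 100 °C) should condense the active methylene with the one-carbon unit and close ring C by attack of the phenol and loss of dimethylamine, giving 9.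

Step 4. Ionisation of the chlorosulfite and return of chloride to C3 may compete with proton removal from the non-acidic C2 position, so that substitution or recovery of the alcohol on work-up takes the place of elimination. The fallback sets out from ketol 7 and comes back at 9; it replaces the base-induced anti elimination by a thermal syn elimination. Treatment of 7 with Burgess reagent (methyl N-(triethylammoniumsulfonyl)carbamate, toluene, 50–80 °C) should give the triethylammonium N-(methoxycarbonyl)sulfamate ester of 7 F3. On warming, F3 should lose the sulfamate through a cyclic six-membered transition state that takes the syn hydrogen at C2, which is always present because C2 carries two hydrogens, and so give 9.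

Step 5. Saturation of the C2–C3 double bond of the chromone may accompany or follow the hydrogenolysis on prolonged contact with hydrogen and palladium. The fallback sets out from 9 and comes back at 10 without a new compound; it replaces reduction by Lewis-acid cleavage. BCl3 with pentamethylbenzene as cation scavenger (CH2Cl2, −78 °C) should remove the benzyl group as a benzyl cation that is trapped by the scavenger, while the methyl ethers and the enone are left untouched at this temperature.

**Further compounds**
F1 | step 3 | racemic 4-(benzyloxy)-2-[1-hydroxy-2-(3,4,5-trimethoxyphenyl)ethyl]-5-methoxyphenol | COc1cc(O)c(C(O)Cc2cc(OC)c(OC)c(OC)c2)cc1OCc1ccccc1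
F2 | step 3 | 1-[5-(benzyloxy)-2-hydroxy-4-methoxyphenyl]-2-(3,4,5-trimethoxyphenyl)ethanone | COc1cc(O)c(C(=O)Cc2cc(OC)c(OC)c(OC)c2)cc1OCc1ccccc1
F3 | step 4 | racemic triethylammonium N-(methoxycarbonyl)sulfamate ester of 7 at the C3 oxygen | COC(=O)[N-]S(=O)(=O)OC1(COc2cc(OC)c(OCc3ccccc3)cc2C1=O)c1cc(OC)c(OC)c(OC)c1.CC[NH+](CC)CC
F0 | step 5 | none | none
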